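**Retrosynthetic overview**
- Last operation: the ten-membered carbocycle and the 3(2H)-furanone form together from an open-chain (Z)-alkenyl iodide / tertiary propargylic alcohol. CO is inserted as C3 in a ring-closing carbonylative Sonogashira coupling, and the transient hydroxy ynone is cycloisomerised by gold.
- That precursor already carries the trans α-methylene lactone and the tiglate. C7–C8 comes from a zinc Barbier allylation with a 3-(bromomethyl)butenolide (sets C7 and C8); C8 is inverted as the tiglate is installed (Mitsunobu).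
- Butenolide (C4–C7, C11–C13, C15): acrolein + propynyl Grignard, Sharpless kinetic resolution (C6), hydroalumination–iodination ((Z)-iodide), acrylate ester, ring-closing metathesis.
- Aldehyde (C8–C10, C1, C2, C14): Sharpless epoxidation of (E)-3-methylpent-2-en-4-yn-1-ol (C10), reductive epoxide opening, oxidation.
- Ring order: butenolide first (it becomes the lactone); carbocycle and furanone last, in one operation; no protecting groups.

Assumption: germacrane locants C1–C15 are used throughout; the given SMILES is read as 4Z and (6R,7R,8R,10R).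

**Step 1**
Reactants: 1 (E)-3-methylpent-2-en-4-yn-1-ol
Product: 2 [(2S,3S)-3-ethynyl-3-methyloxiran-2-yl]methanol
Conditions: Ti(OiPr)4 (10 mol %), L-(+)-diethyl tartrate (12 mol %), t-BuOOH, 4 Å molecular sieves, CH2Cl2, −20 °C
Reagents that add atoms: tert-butyl hydroperoxide, CC(C)(C)OO
Why: Sharpless asymmetric epoxidation of a geraniol-type (E)-trisubstituted allylic alcohol; L-(+)-tartrate gives the (2S,3S)-epoxide, which fixes the future C10 carbinol.

**Step 2**
Reactants: 2 [(2S,3S)-3-ethynyl-3-methyloxiran-2-yl]methanol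
Product: 3 (3R)-3-methylpent-4-yne-1,3-diol
Conditions: NaAlH2(OCH2CH2OMe)2 (1.2 equiv), THF, −20 → 0 °C; aq. potassium sodium tartrate
Reagents that add atoms: none
Why: alkoxide-directed intramolecular hydride delivery to C2 of the 2,3-epoxy alcohol (regioselective reductive epoxide opening) gives the 1,3-diol; the tertiary C–O bond is untouched, so the centre is retained (the descriptor becomes R only through CIP ranking), and low temperature with about one equivalent spares the alkyne.

**Step 3**
Reactants: 3 (3R)-3-methylpent-4-yne-1,3-diol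
Product: 4 (3R)-3-hydroxy-3-methylpent-4-ynal
Conditions: TEMPO (10 mol %), PhI(OAc)2 (1.1 equiv), CH2Cl2, rt; used crude
Reagents that add atoms: none
Why: oxoammonium (TEMPO) oxidation stops at the aldehyde and cannot touch the tertiary alcohol; neutral conditions avoid β-elimination.

**Step 4**
Reactants: 5 acrolein; 6 1-propynylmagnesium bromide (CH3C≡CMgBr)
Product: 7 rac-hex-1-en-4-yn-3-ol
Conditions: THF, −78 °C; sat. aq. NH4Cl
Reagents that add atoms: none
Why: Grignard 1,2-addition to the enal gives the racemic alkenyl alkynyl carbinol.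

**Step 5**
Reactants: 7 rac-hex-1-en-4-yn-3-ol
Product: 8 (3S)-hex-1-en-4-yn-3-ol
Conditions: Ti(OiPr)4 (10 mol %), L-(+)-diisopropyl tartrate (15 mol %), t-BuOOH (0.6 equiv), 4 Å molecular sieves, CH2Cl2, −20 °C, to about 55 % conversion
Reagents that add atoms: none
Why: Sharpless kinetic resolution; with L-(+)-tartrate the (R)-alcohol is epoxidised fast to the erythro epoxy alcohol (removed by chromatography) and the (S)-alcohol, which becomes C6, is recovered in high ee.

**Step 6**
Reactants: 8 (3S)-hex-1-en-4-yn-3-ol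
Product: 10 (3S,4Z)-5-iodohexa-1,4-dien-3-ol, via cyclic alkenylalanate 9 (not isolated)
Conditions: NaAlH2(OCH2CH2OMe)2 (1.5 equiv), THF, 0 °C → rt; then I2, THF, −78 °C
Reagents that add atoms: iodine, II
Why: trans-hydroalumination of the propargylic alkoxide through the five-membered alanate puts Al on the distal alkyne carbon cis to the carbinol, and iodinolysis with retention gives the (Z)-iodide (hydroalumination–iodination); the vinyl group and C6 are untouched.

**Step 7**
Reactants: 10 (3S,4Z)-5-iodohexa-1,4-dien-3-ol; 11 2-(bromomethyl)acrylic acid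
Product: 12 (3S,4Z)-5-iodohexa-1,4-dien-3-yl 2-(bromomethyl)prop-2-enoate
Conditions: DCC (1.1 equiv), DMAP (5 mol %), CH2Cl2, 0 °C
Reagents that add atoms: none
Why: Steglich esterification at low temperature with little DMAP keeps the allylic bromide intact; the C–O bond at C6 is not broken.

**Step 8**
Reactants: 12 (3S,4Z)-5-iodohexa-1,4-dien-3-yl 2-(bromomethyl)prop-2-enoate
Product: 13 (5S)-3-(bromomethyl)-5-[(1Z)-2-iodoprop-1-en-1-yl]furan-2(5H)-one
Conditions: second-generation Grubbs catalyst (5 mol %), toluene, 80 °C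
Reagents that add atoms: none
Why: ring-closing metathesis between the terminal vinyl group and the acrylate alkene closes the butenolide with loss of ethene; the hindered trisubstituted iodoalkene does not take part.

**Step 9**
Reactants: 13 (5S)-3-(bromomethyl)-5-[(1Z)-2-iodoprop-1-en-1-yl]furan-2(5H)-one; 4 (3R)-3-hydroxy-3-methylpent-4-ynal
Product: 14 (4R,5S)-4-[(1S,3R)-1,3-dihydroxy-3-methylpent-4-yn-1-yl]-5-[(1Z)-2-iodoprop-1-en-1-yl]-3-methylideneoxolan-2-one
Conditions: Zn dust, THF / sat. aq. NH4Cl, 0 °C → rt
Reagents that add atoms: none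
Why: Barbier allylation with allylic transposition creates the α-methylene lactone; the aldehyde adds to C7 anti to the C6 substituent (trans lactone), and the ring-locked allylzinc in a closed chair transition state gives the 7,8-anti adduct, i.e. C8 is S (the epimer of the target, corrected in step 10).

**Step 10**
Reactants: 14 (4R,5S)-4-[(1S,3R)-1,3-dihydroxy-3-methylpent-4-yn-1-yl]-5-[(1Z)-2-iodoprop-1-en-1-yl]-3-methylideneoxolan-2-one; 15 tiglic acid ((2E)-2-methylbut-2-enoic acid)
Product: 16 (1R,3R)-3-hydroxy-1-[(2S,3R)-2-[(1Z)-2-iodoprop-1-en-1-yl]-4-methylidene-5-oxooxolan-3-yl]-3-methylpent-4-yn-1-yl (2E)-2-methylbut-2-enoate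
Conditions: PPh3 (2 equiv), DIAD (2 equiv), toluene, 0 °C → rt
Reagents that add atoms: none
Why: Mitsunobu esterification installs the tiglate with clean SN2 inversion at C8 (S → R, the natural 8β-acyloxy configuration); the tertiary propargylic alcohol cannot react.

**Step 11**
Reactants: 16 (1R,3R)-3-hydroxy-1-[(2S,3R)-2-[(1Z)-2-iodoprop-1-en-1-yl]-4-methylidene-5-oxooxolan-3-yl]-3-methylpent-4-yn-1-yl (2E)-2-methylbut-2-enoate
Product: 18 atripliciolide tiglate, via macrocyclic hydroxy ynone 17 (not isolated)
Conditions: PdCl2(PPh3)2 (20 mol %), CuI (10 mol %), Et3N (5 equiv), CO (5 bar), THF, 0.001 M (syringe pump, 12 h), 40 °C; SiO2 plug; then (p-CF3C6H4)3PAuCl (5 mol %), AgOTf (5 mol %), toluene, rt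
Reagents that add atoms: carbon monoxide, [C-]#[O+]
Why: Proposed new method: zerovalent palladium adds to the (Z)-alkenyl iodide with retention, CO inserts to the acylpalladium (favoured over direct coupling by CO pressure and by the greater strain of the nine-membered enyne), and copper-acetylide transfer with reductive elimination closes the ten-membered ring to hydroxy ynone 17 under high dilution; cationic monovalent gold then effects net hydration at C1, attack of the C10 hydroxyl on the C3 carbonyl and dehydration, giving the 3(2H)-furanone with strain release; the closest known reactions are the intermolecular carbonylative Sonogashira coupling of alkenyl iodides with tertiary propargylic alcohols, palladium-catalysed carbonylative macrocyclisations of the Stille type, and gold-catalysed cycloisomerisation of γ-hydroxy alkynones to 3(2H)-furanones; no stereocentre is touched and the 4Z geometry comes from the iodide.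

**Compound list**
1 | (E)-3-methylpent-2-en-4-yn-1-ol | C#C/C(C)=C/CO | starting material
2 | [(2S,3S)-3-ethynyl-3-methyloxiran-2-yl]methanol | C#C[C@]1(C)O[C@H]1CO | intermediate
3 | (3R)-3-methylpent-4-yne-1,3-diol | C#C[C@@](C)(CCO)O | intermediate
4 | (3R)-3-hydroxy-3-methylpent-4-ynal | C#C[C@@](C)(CC=O)O | intermediate
5 | acrolein | C=CC=O | starting material
6 | 1-propynylmagnesium bromide | CC#C[Mg]Br | starting material
7 | rac-hex-1-en-4-yn-3-ol | C=CC(O)C#CC | intermediate
8 | (3S)-hex-1-en-4-yn-3-ol | C=C[C@H](O)C#CC | intermediate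
9 | sodium (5S)-2,2-bis(2-methoxyethoxy)-3-methyl-5-vinyl-2,5-dihydro-1,2-oxaluminol-2-uide (cyclic alkenylalanate) | C=C[C@H]1C=C(C)[Al-](OCCOC)(OCCOC)O1.[Na+] | intermediate (not isolated)
10 | (3S,4Z)-5-iodohexa-1,4-dien-3-ol | C=C[C@H](O)/C=C(/C)I | intermediate
11 | 2-(bromomethyl)acrylic acid | C=C(CBr)C(=O)O | starting material
12 | (3S,4Z)-5-iodohexa-1,4-dien-3-yl 2-(bromomethyl)prop-2-enoate | C=C(CBr)C(=O)O[C@@H](C=C)/C=C(/C)I | intermediate
13 | (5S)-3-(bromomethyl)-5-[(1Z)-2-iodoprop-1-en-1-yl]furan-2(5H)-one | BrCC1=C[C@@H](/C=C(/C)I)OC1=O | intermediate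
14 | (4R,5S)-4-[(1S,3R)-1,3-dihydroxy-3-methylpent-4-yn-1-yl]-5-[(1Z)-2-iodoprop-1-en-1-yl]-3-methylideneoxolan-2-one | C=C1C(=O)O[C@H](/C=C(/C)I)[C@H]1[C@@H](O)C[C@@](C)(O)C#C | intermediate
15 | tiglic acid, (2E)-2-methylbut-2-enoic acid | C/C=C(\C)C(=O)O | starting material
16 | (1R,3R)-3-hydroxy-1-[(2S,3R)-2-[(1Z)-2-iodoprop-1-en-1-yl]-4-methylidene-5-oxooxolan-3-yl]-3-methylpent-4-yn-1-yl (2E)-2-methylbut-2-enoate | C=C1C(=O)O[C@H](/C=C(/C)I)[C@H]1[C@H](OC(=O)/C(C)=C/C)C[C@@](C)(O)C#C | intermediate
17 | (4Z,6R,7R,8R,10R)-10-hydroxy-3-oxo-8-tigloyloxygermacra-4,11(13)-dien-1-yn-12,6-olide (ten-membered hydroxy ynone, trans-fused lactone) | C=C1C(=O)O[C@@H]2/C=C(/C)C(=O)C#C[C@](C)(O)C[C@@H](OC(=O)/C(C)=C/C)[C@@H]12 | intermediate (not isolated)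
18 | atripliciolide tiglate, (4Z,6R,7R,8R,10R) | C=C1C(=O)O[C@@H]2/C=C(/C)C3=CC(=O)[C@@](C)(C[C@@H](OC(=O)/C(C)=C/C)[C@@H]12)O3 | target

**Totals**
Total step count: 11. Longest linear sequence: 8 steps (steps 4–11, from acrolein).

**Three steps most likely to fail**

Step 11 (carbonylative ring closure; oligomerisation or direct enyne coupling may win).

Step 10 (Mitsunobu inversion at a hindered carbinol next to a Michael acceptor; elimination or low conversion). The fallback sets out from 14 and comes back at 16. It replaces SN2 inversion by oxidation and directed reduction. Dess–Martin oxidation of 14 gives (4S,5S)-4-[(3R)-3-hydroxy-3-methylpent-4-ynoyl]-5-[(1Z)-2-iodoprop-1-en-1-yl]-3-methylideneoxolan-2-one F1. Me4NBH(OAc)3 (MeCN / AcOH, −30 °C) delivers hydride from the C10 alkoxyborohydride (Evans–Saksena 1,3-anti reduction; C8–O and C10–O are 1,3-anti in the target) to give (4R,5S)-4-[(1R,3R)-1,3-dihydroxy-3-methylpent-4-yn-1-yl]-5-[(1Z)-2-iodoprop-1-en-1-yl]-3-methylideneoxolan-2-one F2. The secondary alcohol is then acylated with retention by 15 (2,4,6-trichlorobenzoyl chloride, Et3N, DMAP) to give 16.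

Step 2 (hydride may reduce the propargylic alkyne or open the alkynyl epoxide in SN2′ fashion). The fallback sets out from 2 and comes back at 4, by-passing 3. It swaps hydride SN2 opening for single-electron C–O cleavage. TEMPO / PhI(OAc)2 oxidation of 2 gives (2R,3S)-3-ethynyl-3-methyloxirane-2-carbaldehyde F3. SmI2 (2.2 equiv, THF / MeOH, −90 °C) forms the ketyl, which fragments the α C–O bond faster than it dimerises and gives β-hydroxy aldehyde 4 after protonation; the tertiary centre is not involved.

**Further compounds**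
F1 | step 10 | (4S,5S)-4-[(3R)-3-hydroxy-3-methylpent-4-ynoyl]-5-[(1Z)-2-iodoprop-1-en-1-yl]-3-methylideneoxolan-2-one | C=C1C(=O)O[C@H](/C=C(/C)I)[C@H]1C(=O)C[C@@](C)(O)C#C
F2 | step 10 | (4R,5S)-4-[(1R,3R)-1,3-dihydroxy-3-methylpent-4-yn-1-yl]-5-[(1Z)-2-iodoprop-1-en-1-yl]-3-methylideneoxolan-2-one | C=C1C(=O)O[C@H](/C=C(/C)I)[C@H]1[C@H](O)C[C@@](C)(O)C#C
F3 | step 2 | (2R,3S)-3-ethynyl-3-methyloxirane-2-carbaldehyde | C#C[C@]1(C)O[C@H]1C=O
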